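The carbocycle is disconnected at C1–C6. C1 (quaternary, bearing O1 and carboxyl C7) and C4 are 1,4-related in the ring, so a six-membered lactone O4–C7–C1–C2–C3–C4 with the vinyl group C5=C6 on C4 already contains all seven carbons. Ireland–Claisen rearrangement of its silyl ketene acetal forms C1–C6, breaks C4–O4, creates C4=C5 and turns the lactone ring into the cyclohexene, transferring the C4 configuration to C1 (carboxyl trans to O3). The precursor is an all-cis 3,5-bis(silyloxy)-6-vinyl δ-lactone made from L-malic acid by Brown alkoxyallylboration. The new carboxyl later opens a directed epoxide to give quinide, which is diacylated.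

Key step: step 8

Remark: ring atoms carry quinic acid numbers in the text (C1 quaternary, C7 carboxyl, O3 cis to O4, O5 cis to C7); natural (S)-malic acid is used because C1 is erased in step 8, while a single C1 epimer keeps each intermediate one compound, makes the minor face error of step 4 a separable diastereomer and puts the C1 hydrogen axial in lactone 14.
Abbreviations: TBS = tert-butyldimethylsilyl, TES = triethylsilyl, Ipc = isopinocampheyl, MOM = methoxymethyl.

Step 1
Reactants: 1 (S)-malic acid
Product: 2 (S)-2-(2,2-dimethyl-5-oxo-1,3-dioxolan-4-yl)acetic acid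
Conditions: 2,2-dimethoxypropane, TsOH·H2O (cat.), rt
Reagents that add atoms: 2,2-dimethoxypropane, COC(C)(C)OC
Why: Acid-catalysed acetalisation closes the five-membered dioxolanone on the α-hydroxy acid unit in preference to a six-membered ring on the distal carboxyl, so O1 and C7 are masked together and the C1 stereocentre is untouched.

Step 2
Reactants: 2 (S)-2-(2,2-dimethyl-5-oxo-1,3-dioxolan-4-yl)acetic acid
Product: 3 (S)-5-(2-hydroxyethyl)-2,2-dimethyl-1,3-dioxolan-4-one
Conditions: BH3·SMe2, THF, 0 °C → rt; MeOH quench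
Reagents that add atoms: none
Why: Chemoselective borane reduction takes the free carboxylic acid through its acyloxyborane much faster than the ester-like dioxolanone carbonyl, and the neutral quench avoids closure of the new alcohol onto C7.

Step 3
Reactants: 3 (S)-5-(2-hydroxyethyl)-2,2-dimethyl-1,3-dioxolan-4-one
Product: 4 (S)-2-(2,2-dimethyl-5-oxo-1,3-dioxolan-4-yl)acetaldehyde
Conditions: Dess–Martin periodinane, CH2Cl2, 0 °C → rt
Reagents that add atoms: none
Why: Dess–Martin oxidation runs without base, so the β-acyloxy aldehyde should neither eliminate O1 nor epimerise.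

Step 4
Reactants: 4 (S)-2-(2,2-dimethyl-5-oxo-1,3-dioxolan-4-yl)acetaldehyde; 5 allyl methoxymethyl ether
Product: 10 (5S)-5-[(2R,3R)-2-hydroxy-3-(methoxymethoxy)pent-4-en-1-yl]-2,2-dimethyl-1,3-dioxolan-4-one, via alkoxyallyllithium 6 (not isolated), via borate complex 7 (not isolated), via allylborane 8 (not isolated), via borinate 9 (not isolated)
Conditions: 5, s-BuLi, THF, −78 °C; (−)-Ipc2BOMe [from (+)-α-pinene]; BF3·OEt2; then 4, −78 °C; pH 7 buffer, MeOH, 30% H2O2, 0 °C
Reagents that add atoms: none
Why: Brown (Z)-γ-alkoxyallylboration: the Z-allylborane adds through a closed chair (Zimmerman–Traxler) transition state, which makes O3 and O4 syn, and the isopinocampheyl groups direct attack to the Si face of the aldehyde, which should give the 3R,4R adduct under reagent control; the buffered peroxide work-up used for boron aldolates of acyl oxazolidinones should spare the dioxolanone.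

Step 5
Reactants: 10 (5S)-5-[(2R,3R)-2-hydroxy-3-(methoxymethoxy)pent-4-en-1-yl]-2,2-dimethyl-1,3-dioxolan-4-one
Product: 11 (5S)-5-[(2R,3R)-2-(TBS-oxy)-3-(methoxymethoxy)pent-4-en-1-yl]-2,2-dimethyl-1,3-dioxolan-4-one
Conditions: TBSOTf, 2,6-lutidine, CH2Cl2, −78 °C
Reagents that add atoms: tert-butyldimethylsilyl triflate, CC(C)(C)[Si](C)(C)OS(=O)(=O)C(F)(F)F
Why: Silylation with the silyl triflate and a hindered pyridine is fast at −78 °C and caps O3 before it can close a γ-lactone on C7, so that only O4 can lactonise later.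

Step 6
Reactants: 11 (5S)-5-[(2R,3R)-2-(TBS-oxy)-3-(methoxymethoxy)pent-4-en-1-yl]-2,2-dimethyl-1,3-dioxolan-4-one
Product: 13 (3S,5R,6R)-5-(TBS-oxy)-6-ethenyl-3-hydroxyoxan-2-one, via hydroxy dioxolanone 12 (not isolated)
Conditions: ZnBr2, n-PrSH, CH2Cl2, 0 °C; then camphorsulfonic acid (cat.), rt
Reagents that add atoms: none
Why: Lewis acid–thiol acetal cleavage (ZnBr2 activates the MOM acetal, the thiol captures the methoxymethyl group) spares the silyl ether, and the freed allylic O4-H then attacks the activated dioxolanone carbonyl under acid catalysis (6-exo-trig lactonisation) with loss of acetone; no stereocentre is touched.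

Step 7
Reactants: 13 (3S,5R,6R)-5-(TBS-oxy)-6-ethenyl-3-hydroxyoxan-2-one
Product: 14 (3S,5R,6R)-5-(TBS-oxy)-6-ethenyl-3-(TES-oxy)oxan-2-one
Conditions: TESOTf, 2,6-lutidine, CH2Cl2, −78 → 0 °C
Reagents that add atoms: triethylsilyl triflate, CC[Si](CC)(CC)OS(=O)(=O)C(F)(F)F
Why: Silyl triflate silylation of the secondary α-hydroxy lactone; triethylsilyl is chosen because O1 becomes a tertiary ether in step 8 and must then leave together with the O3 silyl group under mild fluoride.

Step 8
Reactants: 14 (3S,5R,6R)-5-(TBS-oxy)-6-ethenyl-3-(TES-oxy)oxan-2-one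
Product: 17 (1R,5R)-5-(TBS-oxy)-1-(TES-oxy)cyclohex-3-ene-1-carboxylic acid, via silyl ketene acetal 15 (not isolated), via trimethylsilyl ester 16 (not isolated)
Conditions: LiN(SiMe3)2, Me3SiCl/Et3N, THF, −78 °C; toluene, 110 °C; aq. citric acid, THF
Reagents that add atoms: none
Why: LiN(SiMe3)2 removes the axial C1 hydrogen and Me3SiCl, present from the start, traps the enolate on oxygen as ketene acetal 15, whose C1=C7 geometry is fixed by the ring. On heating, the axial vinyl group swings over the ring and C6 bonds to C1 while C4–O4 breaks in a concerted, suprafacial [3,3]-sigmatropic shift (Ireland–Claisen rearrangement, of the type known for silyl ketene acetals of alkenyl lactones and 6-alkenyl-1,4-dioxan-2-ones). The cyclohexene ring closes through the C1–C6 bond of this pericyclic array, which the C2–C3 tether forces into a boat (bicyclo[2.2.2]octane-like) geometry; it is not an ionic exo or endo cyclisation. C1 is the only new stereocentre and is controlled by C4: the vinyl group can reach only the lactone face it stands on, so C6 adds there and C7 ends on the opposite face, trans to O3, while C4 becomes sp2. The step needs O-silylation to outrun self-condensation of the enolate and needs the vinyl group axial; in-situ trapping secures the first, and the cis O3–vinyl relation (O3 equatorial when vinyl is axial), with no leaving group on C2, secures the second. Mild acid then hydrolyses only the trimethylsilyl ester.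

Step 9
Reactants: 17 (1R,5R)-5-(TBS-oxy)-1-(TES-oxy)cyclohex-3-ene-1-carboxylic acid
Product: 18 (1R,5R)-1,5-dihydroxycyclohex-3-ene-1-carboxylic acid
Conditions: 48% aq. HF, MeCN, 0 °C → rt; evaporation
Reagents that add atoms: none
Why: Fluoride-driven cleavage of silyl ethers with aqueous HF should remove the tertiary triethylsilyl and the allylic TBS ether in one operation under weakly acidic conditions that spare the allylic alcohol and the alkene.

Step 10
Reactants: 18 (1R,5R)-1,5-dihydroxycyclohex-3-ene-1-carboxylic acid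
Product: 20 quinide, (1S,3R,4R,5R)-1,3,4-trihydroxy-6-oxabicyclo[3.2.1]octan-7-one, via epoxy acid 19 (not isolated)
Conditions: mCPBA, EtOAc, 0 °C → rt; then TsOH·H2O (cat.), 40 °C
Reagents that add atoms: 3-chloroperbenzoic acid, OOC(=O)c1cccc(Cl)c1
Why: Hydroxyl-directed (Henbest) epoxidation: the peracid is hydrogen-bonded to the allylic O3-H and homoallylic O1-H while the carboxyl shields the other face, so oxygen is delivered cis to O3 and sets C4, and the C1 carboxyl, fixed on the opposite face, then opens the epoxide at C5 with inversion in a trans-diaxial 5-exo-tet lactonisation (Fürst–Plattner rule), which sets C5 and leaves no regiochemical choice.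

Step 11
Reactants: 20 quinide
Product: 21 3-O-TBS-quinide
Conditions: TBSCl (1.1 equiv), imidazole, DMF, 0 °C → rt
Reagents that add atoms: tert-butyldimethylsilyl chloride, CC(C)(C)[Si](C)(C)Cl
Why: Silylation with one equivalent of the silyl chloride should pick the equatorial secondary 3-OH over the axial, doubly flanked 4-OH and the tertiary 1-OH, the known selectivity of this lactone.

Step 12
Reactants: 21 3-O-TBS-quinide
Product: 22 allyl 3-O-TBS-quinate
Conditions: allyl alcohol, K2CO3 (cat.), 0 °C; AcOH quench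
Reagents that add atoms: allyl alcohol, C=CCO
Why: Base-catalysed alcoholysis (transesterification) of the strained bridged γ-lactone, as in the known methanolysis of quinide derivatives, is driven by the ring flip to the chair with equatorial ester, O4 and O5, and frees O5-H without touching a stereocentre.

Step 13
Reactants: 23 p-coumaric acid
Product: 25 (E)-3-[4-(TBS-oxy)phenyl]prop-2-enoic acid, via silyl ester 24 (not isolated)
Conditions: TBSCl (2.2 equiv), imidazole, DMF, rt; then K2CO3 (cat.), MeOH/H2O, 0 °C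
Reagents that add atoms: tert-butyldimethylsilyl chloride, CC(C)(C)[Si](C)(C)Cl
Why: Silyl chloride/imidazole silylates phenol and carboxyl, and mild carbonate hydrolyses only the labile silyl ester, leaving the aryl silyl ether.

Step 14
Reactants: 25 (E)-3-[4-(TBS-oxy)phenyl]prop-2-enoic acid
Product: 26 (E)-3-[4-(TBS-oxy)phenyl]prop-2-enoyl chloride
Conditions: (COCl)2, DMF (cat.), CH2Cl2, 0 °C → rt
Reagents that add atoms: oxalyl chloride, ClC(=O)C(=O)Cl
Why: Oxalyl chloride with catalytic DMF (Vilsmeier-type activation) converts the acid into the acid chloride under conditions that the aryl silyl ether and the E-alkene tolerate.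

Step 15
Reactants: 22 allyl 3-O-TBS-quinate; 26 (E)-3-[4-(TBS-oxy)phenyl]prop-2-enoyl chloride
Product: 27 allyl ester of the target with TBS on O3 and on each phenol
Conditions: 26 (2.6 equiv), pyridine, DMAP (cat.), CH2Cl2, 0 °C → rt
Reagents that add atoms: none
Why: DMAP-catalysed acylation with the acid chloride should esterify the two equatorial secondary hydroxyls O4 and O5, while the tertiary O1-H is too hindered to react and the silyl ether on O3 blocks acylation and acyl migration there.

Step 16
Reactants: 27 allyl ester of the target with TBS on O3 and on each phenol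
Product: 28 derivative of the target with TBS on O3 and on each phenol
Conditions: Pd(PPh3)4 (cat.), N-methylaniline, THF, rt
Reagents that add atoms: none
Why: Tsuji–Trost deallylation: zerovalent palladium ionises only the allyl ester and N-methylaniline traps the allyl group under neutral conditions, so the two cinnamate esters stay in place and O3 is still blocked against acyl migration.

Step 17
Reactants: 28 derivative of the target with TBS on O3 and on each phenol
Product: 29 target
Conditions: 48% aq. HF, MeCN, 0 °C → rt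
Reagents that add atoms: none
Why: Fluoride-driven desilylation with aqueous HF removes the O3 silyl ether and both aryl silyl ethers at acidic pH, where ester hydrolysis and acyl migration from O4 to O3 are slow, and should give the target.

Compound list
1 | (S)-malic acid | OC(=O)C[C@H](O)C(=O)O | starting material
2 | (S)-2-(2,2-dimethyl-5-oxo-1,3-dioxolan-4-yl)acetic acid | OC(=O)C[C@@H]1OC(C)(C)OC1=O | intermediate
3 | (S)-5-(2-hydroxyethyl)-2,2-dimethyl-1,3-dioxolan-4-one | OCC[C@@H]1OC(C)(C)OC1=O | intermediate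
4 | (S)-2-(2,2-dimethyl-5-oxo-1,3-dioxolan-4-yl)acetaldehyde | O=CC[C@@H]1OC(C)(C)OC1=O | intermediate
5 | allyl methoxymethyl ether | C=CCOCOC | starting material
6 | (Z)-3-(methoxymethoxy)allyllithium | [Li]C/C=C\OCOC | intermediate
7 | lithium methoxy[(Z)-3-(methoxymethoxy)prop-2-en-1-yl]diisopinocampheylborate | [Li+].COCO/C=C\C[B-](OC)([C@@H]1C[C@@H]2C[C@H]([C@H]1C)C2(C)C)[C@@H]1C[C@@H]2C[C@H]([C@H]1C)C2(C)C | intermediate
8 | [(Z)-3-(methoxymethoxy)prop-2-en-1-yl]diisopinocampheylborane | COCO/C=C\CB([C@@H]1C[C@@H]2C[C@H]([C@H]1C)C2(C)C)[C@@H]1C[C@@H]2C[C@H]([C@H]1C)C2(C)C | intermediate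
9 | diisopinocampheylborinate of alcohol 10 (boron on O3) | C=C[C@@H](OCOC)[C@H](OB([C@@H]2C[C@@H]3C[C@H]([C@H]2C)C3(C)C)[C@@H]2C[C@@H]3C[C@H]([C@H]2C)C3(C)C)C[C@@H]1OC(C)(C)OC1=O | intermediate
10 | (5S)-5-[(2R,3R)-2-hydroxy-3-(methoxymethoxy)pent-4-en-1-yl]-2,2-dimethyl-1,3-dioxolan-4-one | C=C[C@@H](OCOC)[C@H](O)C[C@@H]1OC(C)(C)OC1=O | intermediate
11 | (5S)-5-[(2R,3R)-2-(tert-butyldimethylsilyloxy)-3-(methoxymethoxy)pent-4-en-1-yl]-2,2-dimethyl-1,3-dioxolan-4-one | C=C[C@@H](OCOC)[C@H](O[Si](C)(C)C(C)(C)C)C[C@@H]1OC(C)(C)OC1=O | intermediate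
12 | (5S)-5-[(2R,3R)-2-(tert-butyldimethylsilyloxy)-3-hydroxypent-4-en-1-yl]-2,2-dimethyl-1,3-dioxolan-4-one | C=C[C@@H](O)[C@H](O[Si](C)(C)C(C)(C)C)C[C@@H]1OC(C)(C)OC1=O | intermediate
13 | (3S,5R,6R)-5-(tert-butyldimethylsilyloxy)-6-ethenyl-3-hydroxyoxan-2-one (all three substituents cis) | C=C[C@H]1OC(=O)[C@@H](O)C[C@H]1O[Si](C)(C)C(C)(C)C | intermediate
14 | (3S,5R,6R)-5-(tert-butyldimethylsilyloxy)-6-ethenyl-3-(triethylsilyloxy)oxan-2-one | C=C[C@H]1OC(=O)[C@@H](O[Si](CC)(CC)CC)C[C@H]1O[Si](C)(C)C(C)(C)C | intermediate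
15 | (2R,3R)-3-(tert-butyldimethylsilyloxy)-2-ethenyl-5-(triethylsilyloxy)-6-(trimethylsilyloxy)-3,4-dihydro-2H-pyran | C=C[C@H]1OC(O[Si](C)(C)C)=C(O[Si](CC)(CC)CC)C[C@H]1O[Si](C)(C)C(C)(C)C | intermediate
16 | trimethylsilyl (1R,5R)-5-(tert-butyldimethylsilyloxy)-1-(triethylsilyloxy)cyclohex-3-ene-1-carboxylate | C1=C[C@H](O[Si](C)(C)C(C)(C)C)C[C@@](O[Si](CC)(CC)CC)(C(=O)O[Si](C)(C)C)C1 | intermediate
17 | (1R,5R)-5-(tert-butyldimethylsilyloxy)-1-(triethylsilyloxy)cyclohex-3-ene-1-carboxylic acid (quinic numbering: O1, O3 cis; alkene C4=C5) | C1=C[C@H](O[Si](C)(C)C(C)(C)C)C[C@@](O[Si](CC)(CC)CC)(C(=O)O)C1 | intermediate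
18 | (1R,5R)-1,5-dihydroxycyclohex-3-ene-1-carboxylic acid | C1=C[C@H](O)C[C@@](O)(C(=O)O)C1 | intermediate
19 | (1S,3S,5R,6R)-3,5-dihydroxy-7-oxabicyclo[4.1.0]heptane-3-carboxylic acid (epoxide cis to both hydroxyls, trans to the carboxyl) | O[C@@H]1C[C@@](O)(C(=O)O)C[C@@H]2O[C@H]12 | intermediate
20 | quinide, (1S,3R,4R,5R)-1,3,4-trihydroxy-6-oxabicyclo[3.2.1]octan-7-one | O[C@@]12C[C@@H](O)[C@@H](O)[C@@H](C1)OC2=O | intermediate
21 | 3-O-(tert-butyldimethylsilyl)quinide (silyl ether on the equatorial 3-hydroxyl) | O[C@@]12C[C@@H](O[Si](C)(C)C(C)(C)C)[C@@H](O)[C@@H](C1)OC2=O | intermediate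
22 | prop-2-en-1-yl 3-O-(tert-butyldimethylsilyl)quinate | C=CCOC(=O)[C@]1(O)C[C@@H](O[Si](C)(C)C(C)(C)C)[C@@H](O)[C@H](O)C1 | intermediate
23 | p-coumaric acid | O=C(O)/C=C/c1ccc(O)cc1 | starting material
24 | tert-butyldimethylsilyl (E)-3-[4-(tert-butyldimethylsilyloxy)phenyl]prop-2-enoate | CC(C)(C)[Si](C)(C)OC(=O)/C=C/c1ccc(O[Si](C)(C)C(C)(C)C)cc1 | intermediate
25 | (E)-3-[4-(tert-butyldimethylsilyloxy)phenyl]prop-2-enoic acid | OC(=O)/C=C/c1ccc(O[Si](C)(C)C(C)(C)C)cc1 | intermediate
26 | (E)-3-[4-(tert-butyldimethylsilyloxy)phenyl]prop-2-enoyl chloride | ClC(=O)/C=C/c1ccc(O[Si](C)(C)C(C)(C)C)cc1 | intermediate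
27 | prop-2-en-1-yl ester of the target with tert-butyldimethylsilyl on O3 and on each phenol | C=CCOC(=O)[C@]1(O)C[C@@H](O[Si](C)(C)C(C)(C)C)[C@@H](OC(=O)/C=C/c2ccc(O[Si](C)(C)C(C)(C)C)cc2)[C@H](OC(=O)/C=C/c2ccc(O[Si](C)(C)C(C)(C)C)cc2)C1 | intermediate
28 | derivative of the target with tert-butyldimethylsilyl on O3 and on each phenol | OC(=O)[C@]1(O)C[C@@H](O[Si](C)(C)C(C)(C)C)[C@@H](OC(=O)/C=C/c2ccc(O[Si](C)(C)C(C)(C)C)cc2)[C@H](OC(=O)/C=C/c2ccc(O[Si](C)(C)C(C)(C)C)cc2)C1 | intermediate
29 | target | O=C(/C=C/c1ccc(O)cc1)O[C@@H]1[C@H](O)C[C@@](O)(C(=O)O)C[C@H]1OC(=O)/C=C/c1ccc(O)cc1 | target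

Total step count: 17. Longest linear sequence: 15 steps (steps 1–12 and 15–17).

Steps most likely to fail

Step 8. The lactone enolate may condense with unreacted lactone before it is silylated, or the ketene acetal may decompose before the strained boat transition state is reached, so that the C1–C6 bond does not form. The fallback sets out from lactone 14 and returns at acid 17; it makes the same bond by enolate alkylation, which keeps the face control by the tether. Hydroboration of the vinyl group (9-BBN, THF; NaBO3·4H2O) should give the 6-(2-hydroxyethyl) lactone F1, and I2/PPh3/imidazole the 6-(2-iodoethyl) lactone F2. LiN(SiMe3)2 (THF, −78 → 0 °C) should close the bridged lactone 6-(TBS-oxy)-4-(TES-oxy)-2-oxabicyclo[2.2.2]octan-3-one F3 by 6-exo-tet alkylation, in which C6 can reach C1 only on the face of the side chain. NaOMe/MeOH opens it to the methyl 4-hydroxycyclohexanecarboxylate F4 (O4 cis to the ester). Martin sulfurane dehydrates by anti elimination, for which only a C5 hydrogen is available because the C3 hydrogen is cis to O4, to the methyl cyclohex-3-enecarboxylate F5. LiOH (THF/H2O) then hydrolyses the ester to 17.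

Step 10. In the polar solvent needed to dissolve 18 the hydrogen-bond guidance of the peracid is weakened, so oxygen may also be delivered to the face of the carboxyl, giving an epoxide that cannot lactonise. The fallback sets out from 18 and returns at epoxy acid 19; it moves the epoxidation to a lipophilic ester so that it runs in CH2Cl2. Allyl bromide/KHCO3 in DMF should give the allyl dihydroxy ester F6, and mCPBA in CH2Cl2 (or t-BuOOH with VO(acac)2) the cis-epoxy allyl ester F7. Pd(PPh3)4/N-methylaniline then frees 19, which is lactonised to 20 as in the second half of step 10.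

Step 12. Under base the silyl group may migrate from O3 to the neighbouring cis O4, or the hydroxy ester may close back to the lactone on concentration. The fallback sets out from 21 and returns at 22; it replaces the reversible alcoholysis by irreversible hydrolysis and carboxylate alkylation. LiOH (1 equiv, THF/H2O, 0 °C) should open the lactone to 3-O-TBS-quinic acid F8 (handled as its salt), and allyl bromide with KHCO3 in DMF alkylates only the carboxylate to give 22.

Further compounds
F1 | step 8 | (3S,5R,6R)-5-(tert-butyldimethylsilyloxy)-6-(2-hydroxyethyl)-3-(triethylsilyloxy)oxan-2-one | OCC[C@H]1OC(=O)[C@@H](O[Si](CC)(CC)CC)C[C@H]1O[Si](C)(C)C(C)(C)C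
F2 | step 8 | (3S,5R,6R)-5-(tert-butyldimethylsilyloxy)-6-(2-iodoethyl)-3-(triethylsilyloxy)oxan-2-one | ICC[C@H]1OC(=O)[C@@H](O[Si](CC)(CC)CC)C[C@H]1O[Si](C)(C)C(C)(C)C
F3 | step 8 | 6-(tert-butyldimethylsilyloxy)-4-(triethylsilyloxy)-2-oxabicyclo[2.2.2]octan-3-one (silyloxy on C6 syn to the C7–C8 bridge) | O=C1O[C@@H]2CC[C@@]1(O[Si](CC)(CC)CC)C[C@H]2O[Si](C)(C)C(C)(C)C
F4 | step 8 | methyl 3-(tert-butyldimethylsilyloxy)-4-hydroxy-1-(triethylsilyloxy)cyclohexane-1-carboxylate (O1 and O3 cis; O4 cis to the ester) | COC(=O)[C@]1(O[Si](CC)(CC)CC)C[C@@H](O[Si](C)(C)C(C)(C)C)[C@H](O)CC1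
F5 | step 8 | methyl (1R,5R)-5-(tert-butyldimethylsilyloxy)-1-(triethylsilyloxy)cyclohex-3-ene-1-carboxylate | COC(=O)[C@]1(O[Si](CC)(CC)CC)C[C@@H](O[Si](C)(C)C(C)(C)C)C=CC1
F6 | step 10 | prop-2-en-1-yl (1R,5R)-1,5-dihydroxycyclohex-3-ene-1-carboxylate | C1=C[C@H](O)C[C@@](O)(C(=O)OCC=C)C1
F7 | step 10 | prop-2-en-1-yl (1S,3S,5R,6R)-3,5-dihydroxy-7-oxabicyclo[4.1.0]heptane-3-carboxylate | O[C@@H]1C[C@@](O)(C(=O)OCC=C)C[C@@H]2O[C@H]12
F8 | step 12 | 3-O-(tert-butyldimethylsilyl)quinic acid | OC(=O)[C@]1(O)C[C@@H](O[Si](C)(C)C(C)(C)C)[C@@H](O)[C@H](O)C1
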